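## Structural features

- The target has five benzene rings and two dihydropyran rings. The upper chroman (O1, C2, C3, C4, benzo ring A) carries ring B (2-hydroxy-4,5-dimethoxyphenyl) on C3 and the central ring D on C4. The lower chroman (benzo ring A′) is attached through C3′ to ring D.
- Ring D is 1,2,4,6-tetrasubstituted: C1 is bonded to C4, C2 carries OMe, C4 carries OH and C6 carries C3′. The C4–ring D bond is therefore flanked by two ortho substituents.
- C3 and C4 are adjacent and trans, (3R,4S). C3′ is (R), stands alone and is four bonds from C4 across ring D, so it cannot relay its configuration to the upper pair.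
- The four free phenols sit on electron-rich rings and are oxidation-sensitive. C4 is a diaryl methine ortho or para to oxygen on two rings and ionises in strong acid. C3 epimerises whenever C2 is a carbonyl.
- The real difficulty is the congested C3–C4 bond with control of both centres beside a di-ortho-substituted ring D, together with the ordering of seven aryl oxygen substituents (three methyl ethers, four hydroxyls).
- The key step exploits the state before C3–C4 exists: C4 is then the CH2 of a diarylmethane between ring A and ring D, with two hydridic hydrogens. O1 of ring A can hold the ring B aryldiazoacetyl unit as an aryl ester, so the carbene carbon (future C3; ring B donor, C2 acceptor) lies six atoms from C4–H.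

## Logic of the disconnections

**35 ⇒ 34 ⇒ 33.** Three O–CH2Ph bonds and one O–Si bond are cut. The phenols stay masked to the end because they are the most fragile groups. The forward steps must leave the chroman C–O bonds and C4 untouched, which fluoride and neutral hydrogenolysis do.

**33 ⇒ 32 ⇒ 31.** The O1–C2 ether bond is cut and C2 is raised to the carbonyl level. This reveals a six-membered aryl lactone in which C3 is the α-carbon. The forward steps must reduce without epimerising C3 and must alkylate O1 on C2 while the ring B oxygen is still masked, so that only O1 can close a ring.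

**31 ⇒ 29.** The C3–C4 bond is cut. It is the one bond joining both upper stereocentres, and removing it takes away a ring and two stereocentres and leaves a diarylmethane tied to an aryldiazoacetate only through the ester. The forward step must choose one of two C–H bonds and must prefer C–H insertion over attack on an arene. C3 can be corrected afterwards through 30.

**29 ⇒ 28 ⇒ 23 + 27.** The C=N2 unit and the acyl C2–O1 bond are cut. This splits the molecule into a phenol holding rings A, D and the lower chroman, and the ring B acid. The forward steps need a diazo transfer that does not cleave the aryl ester, and a ring B protecting group with no C–H on the atom bound to oxygen.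

**27 ⇒ 26 ⇒ 25 ⇒ 24.** The O–Si bond is cut and the aryl C–O bond is traced back to C–Br. This reaches a commercial bromo acid with the ring B pattern already in place. The forward step is a hydroxylation of an electron-rich aryl bromide.

**23 ⇒ 22 ⇒ 21.** The O1′–C2′ bond of the lower chroman is cut and both ortho phenols are put back as allyl ethers. The forward closure must select between two free phenols, which ring size does (six against nine members).

**21 ⇒ 20 ⇒ 19 ⇒ 14 + 18, and 18 ⇒ 17 ⇒ 16 ⇒ 15.** The C3′–C4′ bond is cut. C3′ is α to a carboxyl-derived carbon and bears ring D, so an auxiliary-controlled enolate benzylation sets it. The demand is face selectivity of the enolate and a labile, electron-rich benzyl bromide.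

**14 ⇒ 13 ⇒ 11 + 12, and 11 ⇒ 10 ⇒ 9 ⇒ 4 + 7 (through 8).** The N–acyl bond is cut. Then the bond from the future C4 to C4a of ring A is cut, after oxygen is put back on that carbon. The aldehyde carbon of 4 is the future C4, and ring A enters as a carbon nucleophile, so no Friedel–Crafts regiochemistry arises. The diarylmethane is fixed before any stereocentre exists. The forward steps need aldehyde addition in the presence of an ester and an ionic reduction that spares allyl and benzyl ethers.

**4 ⇒ 3 ⇒ 2 ⇒ 1, and 7 ⇒ 6 ⇒ 5.** The O–Me, O–Bn and ring D C1–CHO bonds are cut, and on the other branch O–allyl and C–I. Formylation of symmetrical 1 makes the two hydroxyls different (one becomes chelated), so benzyl and methyl can be placed in turn. The demand is regioselective formylation and iodination.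

## Other disconnections considered

**Alternative 1:** The cut removes the C3–ring B bond and the C4–C4a bond together and leaves ring D on an alkene.
- **Forward step.** A conjunctive coupling: A4, after bromine–lithium exchange, adds to boron of the (E)-alkenylboronic ester A2. The arylpalladium species from triflate A3 (Pd(OAc)2, MandyPhos ligand) then induces a 1,2-shift of ring B from boron to C3 while ring A is delivered to C4, giving the secondary boronic ester A1.
- **In its favour.** Three fragments of similar size are joined at once. Both stereocentres arise together, and anti addition across the E alkene gives the required relative configuration directly. No diazo compound is handled. Ring B oxygen can stay a benzyl ether, so one hydrogenolysis ends the synthesis; on protecting-group economy this alternative is the better plan.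
- **Against it here.** A β-aryl group on the alkenyl boron ate complex is the difficult case for this reaction, because direct transmetallation and slow migration compete. Here that group is ring D with two ortho substituents, and both the migrating aryl and the triflate are ortho-oxygenated. A1 has boron where C2 must be, so a Matteson one-carbon homologation at a hindered secondary benzylic boronate, oxidation, removal of the methoxymethyl group and Mitsunobu closure still follow.
- **Comparison.** The ligand must impose facial selectivity next to C3′, which is no easier than what the carbene catalyst must do (equal). About five steps follow the key step against four in the chosen plan, and A2 needs a ring D aldehyde that already carries the lower chroman, so step economy is about equal. The chosen plan forms the bond intramolecularly through a six-atom tether, not by a three-component encounter at a crowded alkene.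

**Alternative 2:** The cut opens ring D itself, at its C1–C2 and C5–C6 bonds.
- **Forward step.** Alkynone A6 (ring A aroyl on one alkyne carbon, C3′ on the other) and the electron-rich diene A7 undergo a thermal [4+2] cycloaddition. Acidic work-up removes methanol and the silyl group and aromatises the adduct to benzophenone A5.
- **In its favour.** The polarity of the diene writes the ring D pattern: the acetal carbon ends next to the carbonyl-bearing carbon and the siloxy carbon para to it. The methoxy group and the free hydroxyl are thus placed and told apart in one step. On ring D regiochemistry this is better than the chosen plan, which relies on a regioselective formylation and two selective O-alkylations. The step is pericyclic, needs no catalyst and is more predictable than a carbene insertion.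
- **Against it here.** It creates neither upper stereocentre. C4 arrives as the carbonyl of a di-ortho-substituted benzophenone, and ring B, C3 and C2 must still be attached and both centres set, for example by addition to a hindered diaryl ketone, dehydration and asymmetric reduction of a tetrasubstituted alkene. C3′ of A6 is γ to an ynone and may isomerise to an allenone on heating. The free phenol of A5 must be protected again.
- **Comparison.** The chosen plan is clearly shorter after the key step (four steps against at least seven). Up to the key step the two are comparable.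

**Alternative 3:** The cut removes C3–C4 and O1–C2 together.
- **Forward step.** Sulfone A9 with Cs2CO3 releases the ortho-quinone methide A10. Acid A11 is activated with pivaloyl chloride and taken up by HyperBTM as its ammonium enolate, which adds to C4 and is then acylated by the ring A phenoxide to give lactone A8.
- **In its favour.** It forms the same C3–C4 bond as the chosen plan plus the acyl–oxygen bond in one operation, so esterification and diazo transfer fall away (two steps fewer). It is metal-free and needs no diazo compound. Lewis-base-catalysed enolate additions to ortho-quinone methides are an established reaction class, which the lactone closure of the chosen plan is not. On precedent and step count this alternative is the better one. Ring B can be a benzyl ether, which saves a deprotection.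
- **Against it here.** A10 has a benzyloxy donor para to the methide-bearing ring carbon and a di-ortho-substituted ring D on the methide carbon, so it is a weak, hindered electrophile that may form as an E/Z mixture. The nucleophile is an ortho-substituted arylacetic acid, a sluggish class in this catalysis. C4 is set in a bimolecular step in which the catalyst must overrule C3′. A9 must be made from a benzhydrol with a free ortho-phenol after the lower chroman is complete.
- **Comparison.** A8 and 31 differ only in the ring B protecting group, and both allow C3 to be corrected by epimerisation (equal). The chosen plan replaces a face-selective bimolecular addition by an intramolecular choice between two C–H bonds held six atoms from the carbene, which is why it is preferred. Because Alternative 3 rests on known chemistry, it serves as the fallback for the key step.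

Key step: step 20

**Assumption:** the target SMILES encodes a trans upper chroman, (3R,4S), and a (3R) lower chroman; every structure below is drawn to that.

**Remark on the key step:** the two C4 hydrogens of 29 are diastereotopic, not enantiotopic, because C3′ is already stereogenic. The catalyst therefore acts in a matched or mismatched pairing and its antipode is chosen accordingly.

**Remark on the precursor:** ring A is attached before the lower chroman is built, so the reduction to the diarylmethane precedes all stereocentres and the ring A and ring A′ phenols share one protecting group. The ring B silyl ether is kept because a benzyl ether would put an ether C–H five atoms from the carbene.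

## Route

Step 1
Reactants: 1 methyl (3,5-dihydroxyphenyl)acetate
Product: 2 methyl (2-formyl-3,5-dihydroxyphenyl)acetate
Conditions: POCl3, DMF, MeCN, 0 °C to rt; then H2O, NaOAc, 50 °C
Reagents that add atoms: N,N-dimethylformamide CN(C)C=O; water O
Why: Vilsmeier–Haack formylation of a resorcinol; the chloroiminium ion should attack C2 (para to one OH, ortho to the other), the site taken in orcinol formylation, in preference to C4 between the two hydroxyls, and the iminium is hydrolysed on work-up.

Step 2
Reactants: 2 methyl (2-formyl-3,5-dihydroxyphenyl)acetate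
Product: 3 methyl [5-(benzyloxy)-2-formyl-3-hydroxyphenyl]acetate
Conditions: BnBr, NaHCO3, KI (cat.), MeCN, 60 °C
Reagents that add atoms: benzyl bromide BrCc1ccccc1
Why: Williamson etherification; the OH ortho to the formyl group is held in a hydrogen bond and is less nucleophilic, so a weak base should alkylate only the OH para to the aldehyde.

Step 3
Reactants: 3 methyl [5-(benzyloxy)-2-formyl-3-hydroxyphenyl]acetate
Product: 4 methyl [5-(benzyloxy)-2-formyl-3-methoxyphenyl]acetate
Conditions: MeI, K2CO3, DMF, rt
Reagents that add atoms: iodomethane CI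
Why: Williamson methylation of the remaining chelated phenol with the stronger base; carbonate does not alkylate the arylacetate CH2 or touch the aldehyde.

Step 4
Reactants: 5 3-(benzyloxy)phenol
Product: 6 5-(benzyloxy)-2-iodophenol
Conditions: I2, NaHCO3, THF/H2O, 0 °C to rt
Reagents that add atoms: iodine [I][I]
Why: Electrophilic iodination of the phenoxide; attack ortho to O– at the unhindered carbon para to OBn is expected over the carbon between the two oxygens, with one equivalent of iodine limiting the reaction to mono-iodination.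

Step 5
Reactants: 6 5-(benzyloxy)-2-iodophenol
Product: 7 2-(allyloxy)-4-(benzyloxy)-1-iodobenzene
Conditions: allyl bromide, K2CO3, acetone, reflux
Reagents that add atoms: allyl bromide C=CCBr
Why: Williamson allylation; allyl is chosen because it survives Grignard formation, CF3CO2H/Et3SiH, amide bases and LiBH4 and is later removed without touching benzyl ethers.

Step 6
Reactants: 7 2-(allyloxy)-4-(benzyloxy)-1-iodobenzene; 4 methyl [5-(benzyloxy)-2-formyl-3-methoxyphenyl]acetate
Product: 10 1-[2-(allyloxy)-4-(benzyloxy)phenyl]-6-(benzyloxy)-8-methoxyisochroman-3-one (racemic), via aryl Grignard reagent 8 (not isolated), via chloromagnesium alkoxide 9 (not isolated)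
Conditions: i-PrMgCl·LiCl, THF, –15 °C; then 4, –40 °C to rt; aq. NH4Cl
Reagents that add atoms: none
Why: Iodine–magnesium exchange gives 8 at a temperature where it does not attack esters; 1,2-addition to the aldehyde is much faster than ester addition or enolisation, and alkoxide 9 should close the six-membered lactone on warming (intramolecular transesterification); the carbinol centre is racemic and is removed in step 7.

Step 7
Reactants: 10 1-[2-(allyloxy)-4-(benzyloxy)phenyl]-6-(benzyloxy)-8-methoxyisochroman-3-one
Product: 11 {2-[2-(allyloxy)-4-(benzyloxy)benzyl]-5-(benzyloxy)-3-methoxyphenyl}acetic acid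
Conditions: Et3SiH, CF3CO2H, CH2Cl2, 0 °C to rt
Reagents that add atoms: none
Why: Ionic hydrogenation; acid ionises the doubly benzylic lactone C–O bond to a diarylmethyl cation stabilised by ortho and para oxygens on both rings, and Et3SiH delivers hydride, releasing the carboxylic acid directly; allyl and benzyl aryl ethers are expected to persist at this temperature.

Step 8
Reactants: 11 {2-[2-(allyloxy)-4-(benzyloxy)benzyl]-5-(benzyloxy)-3-methoxyphenyl}acetic acid; 12 (R)-4-benzyloxazolidin-2-one
Product: 14 (R)-4-benzyl-3-({2-[2-(allyloxy)-4-(benzyloxy)benzyl]-5-(benzyloxy)-3-methoxyphenyl}acetyl)oxazolidin-2-one, via mixed pivalic anhydride 13 (not isolated)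
Conditions: t-BuCOCl, Et3N, THF, –20 °C; then LiCl, 12, –20 °C to rt
Reagents that add atoms: none
Why: N-acylation of the oxazolidinone through mixed anhydride 13 under LiCl/Et3N; the nucleophile attacks the unhindered arylacetyl carbonyl and not the pivaloyl carbonyl.

Step 9
Reactants: 15 4-(benzyloxy)-2-hydroxybenzaldehyde
Product: 16 2-(allyloxy)-4-(benzyloxy)benzaldehyde
Conditions: allyl bromide, K2CO3, DMF, rt
Reagents that add atoms: allyl bromide C=CCBr
Why: Williamson allylation of the chelated phenol; the same protecting group as in 7 is used so that both are removed together in step 14.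

Step 10
Reactants: 16 2-(allyloxy)-4-(benzyloxy)benzaldehyde
Product: 17 [2-(allyloxy)-4-(benzyloxy)phenyl]methanol
Conditions: NaBH4, MeOH/THF, 0 °C
Reagents that add atoms: none
Why: Borohydride reduction of an aryl aldehyde; ethers are inert.

Step 11
Reactants: 17 [2-(allyloxy)-4-(benzyloxy)phenyl]methanol
Product: 18 2-(allyloxy)-4-(benzyloxy)-1-(bromomethyl)benzene
Conditions: PBr3, Et2O, 0 °C; used at once
Reagents that add atoms: phosphorus tribromide BrP(Br)Br
Why: Conversion of a benzylic alcohol into the bromide through its phosphite ester; the ortho/para-dialkoxybenzyl bromide is labile and is therefore taken crude into step 12.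

Step 12
Reactants: 14 (R)-4-benzyl-3-({2-[2-(allyloxy)-4-(benzyloxy)benzyl]-5-(benzyloxy)-3-methoxyphenyl}acetyl)oxazolidin-2-one; 18 2-(allyloxy)-4-(benzyloxy)-1-(bromomethyl)benzene
Product: 20 (R)-3-[(2R)-3-[2-(allyloxy)-4-(benzyloxy)phenyl]-2-{2-[2-(allyloxy)-4-(benzyloxy)benzyl]-5-(benzyloxy)-3-methoxyphenyl}propanoyl]-4-benzyloxazolidin-2-one, via sodium Z-enolate 19 (not isolated)
Conditions: NaN(SiMe3)2, THF, –78 °C; then 18, –78 to –40 °C
Reagents that add atoms: none
Why: Evans asymmetric alkylation; the base gives the chelated Z-enolate 19, the benzyl group of the (R)-auxiliary shields one face and the benzylic bromide enters from the other, which sets C3′ as R; the diarylmethane CH2 is far less acidic than the imide and stays untouched.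

Step 13
Reactants: 20 (R)-3-[(2R)-3-[2-(allyloxy)-4-(benzyloxy)phenyl]-2-{2-[2-(allyloxy)-4-(benzyloxy)benzyl]-5-(benzyloxy)-3-methoxyphenyl}propanoyl]-4-benzyloxazolidin-2-one
Product: 21 (2R)-3-[2-(allyloxy)-4-(benzyloxy)phenyl]-2-{2-[2-(allyloxy)-4-(benzyloxy)benzyl]-5-(benzyloxy)-3-methoxyphenyl}propan-1-ol
Conditions: LiBH4, H2O (1 equiv), Et2O/THF, 0 °C to rt
Reagents that add atoms: none
Why: Reductive cleavage of the imide at the exocyclic carbonyl to the primary alcohol; the intermediate aldehyde is reduced faster than it enolises, so C3′ should be retained, and the auxiliary is recovered.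

Step 14
Reactants: 21 (2R)-3-[2-(allyloxy)-4-(benzyloxy)phenyl]-2-{2-[2-(allyloxy)-4-(benzyloxy)benzyl]-5-(benzyloxy)-3-methoxyphenyl}propan-1-ol
Product: 22 (2R)-2-{5-(benzyloxy)-2-[4-(benzyloxy)-2-hydroxybenzyl]-3-methoxyphenyl}-3-[4-(benzyloxy)-2-hydroxyphenyl]propan-1-ol
Conditions: Pd(PPh3)4 (cat.), morpholine, THF, rt
Reagents that add atoms: none
Why: Tsuji–Trost deallylation; zerovalent palladium ionises both allyl aryl ethers to allylpalladium complexes that morpholine captures, while benzyl ethers and the alcohol are inert.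

Step 15
Reactants: 22 (2R)-2-{5-(benzyloxy)-2-[4-(benzyloxy)-2-hydroxybenzyl]-3-methoxyphenyl}-3-[4-(benzyloxy)-2-hydroxyphenyl]propan-1-ol
Product: 23 5-(benzyloxy)-2-({4-(benzyloxy)-2-[(3R)-7-(benzyloxy)chroman-3-yl]-6-methoxyphenyl}methyl)phenol
Conditions: PPh3, DIAD, THF (dilute), 0 °C to rt
Reagents that add atoms: none
Why: Mitsunobu etherification; the primary alcohol is activated as its oxyphosphonium ion and displaced by the ring A′ phenoxide in a 6-exo-tet closure, whereas the ring A phenol would need a nine-membered ring and stays free; C3′ is not a reacting centre.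

Step 16
Reactants: 24 (2-bromo-4,5-dimethoxyphenyl)acetic acid
Product: 25 (2-hydroxy-4,5-dimethoxyphenyl)acetic acid
Conditions: CuI (cat.), 8-hydroxyquinoline (cat.), KOH, DMSO/H2O, 110 °C, argon; then aq. HCl, 0 °C
Reagents that add atoms: potassium hydroxide [K+].[OH-]
Why: Ullmann-type copper-catalysed hydroxylation of an aryl bromide, assisted by the ortho carboxylate; cold acidification and immediate use limit lactonisation to the benzofuranone.

Step 17
Reactants: 25 (2-hydroxy-4,5-dimethoxyphenyl)acetic acid
Product: 27 {2-[(tert-butyldimethylsilyl)oxy]-4,5-dimethoxyphenyl}acetic acid, via silyl ester 26 (not isolated)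
Conditions: t-BuMe2SiCl, imidazole, DMF, rt; then AcOH/THF/H2O, rt
Reagents that add atoms: tert-butyldimethylsilyl chloride CC(C)(C)[Si](C)(C)Cl
Why: Silylation of both the phenol and the carboxyl group, then selective hydrolysis of the far more labile silyl ester 26 under mild acid, which leaves the aryl silyl ether.

Step 18
Reactants: 23 5-(benzyloxy)-2-({4-(benzyloxy)-2-[(3R)-7-(benzyloxy)chroman-3-yl]-6-methoxyphenyl}methyl)phenol; 27 {2-[(tert-butyldimethylsilyl)oxy]-4,5-dimethoxyphenyl}acetic acid
Product: 28 5-(benzyloxy)-2-({4-(benzyloxy)-2-[(3R)-7-(benzyloxy)chroman-3-yl]-6-methoxyphenyl}methyl)phenyl {2-[(tert-butyldimethylsilyl)oxy]-4,5-dimethoxyphenyl}acetate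
Conditions: EDC·HCl, DMAP (cat.), CH2Cl2, 0 °C to rt
Reagents that add atoms: none
Why: Steglich-type esterification; 23 has a single free hydroxyl, so the acyl group can go only to O1 of ring A.

Step 19
Reactants: 28 5-(benzyloxy)-2-({4-(benzyloxy)-2-[(3R)-7-(benzyloxy)chroman-3-yl]-6-methoxyphenyl}methyl)phenyl {2-[(tert-butyldimethylsilyl)oxy]-4,5-dimethoxyphenyl}acetate
Product: 29 5-(benzyloxy)-2-({4-(benzyloxy)-2-[(3R)-7-(benzyloxy)chroman-3-yl]-6-methoxyphenyl}methyl)phenyl diazo{2-[(tert-butyldimethylsilyl)oxy]-4,5-dimethoxyphenyl}acetate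
Conditions: 4-acetamidobenzenesulfonyl azide, DBU, MeCN, 0 °C
Reagents that add atoms: 4-acetamidobenzenesulfonyl azide CC(=O)Nc1ccc(cc1)S(=O)(=O)N=[N+]=[N-]
Why: Regitz diazo transfer to the α-carbon of an aryl arylacetate, the only position acidic enough for DBU; low temperature and dry solvent are chosen to spare the aryl ester and the aryl silyl ether.

Step 20
Reactants: 29 5-(benzyloxy)-2-({4-(benzyloxy)-2-[(3R)-7-(benzyloxy)chroman-3-yl]-6-methoxyphenyl}methyl)phenyl diazo{2-[(tert-butyldimethylsilyl)oxy]-4,5-dimethoxyphenyl}acetate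
Product: 31 (3R,4S)-7-(benzyloxy)-4-{4-(benzyloxy)-2-[(3R)-7-(benzyloxy)chroman-3-yl]-6-methoxyphenyl}-3-{2-[(tert-butyldimethylsilyl)oxy]-4,5-dimethoxyphenyl}chroman-2-one, via cis lactone 30 (not isolated)
Conditions: Rh2(S-PTAD)4 (1 mol %), CH2Cl2, 4 Å MS, slow addition of 29, 25–40 °C; then DBU (cat.), rt
Reagents that add atoms: none
Why: Proposed new method: Rh2(S-PTAD)4 expels N2 from 29 and forms a rhodium carbene stabilised by ring B as donor and the aryl ester as acceptor; from the s-cis ester rotamer the carbene carbon accepts hydride character from one C4–H in a concerted three-centre transition state and the C3–C4 bond forms with retention at C4. The closest known reaction type is the dirhodium-catalysed enantioselective benzylic C–H insertion of aryldiazoacetate (donor/acceptor) carbenes, established intermolecularly and for five-membered closures but not for this six-membered aryl-ester lactone. The ring closes by 1,6-insertion through a six-membered transition state made of the carbene carbon, C2, O1, C8a, C4a and C4. C4 is controlled by the chiral carboxylate pocket, which must choose between the two C4 hydrogens; these are diastereotopic because C3′ is already stereogenic, so the pairing is matched or mismatched and Rh2(R-PTAD)4 is the alternative if S-PTAD is mismatched. C3 forms in the same transition state but is epimerisable, so DBU added after nitrogen evolution should convert any cis epimer 30 into the more stable trans lactone 31. The step needs C(sp3)–H insertion to outrun attack on C8 of ring A, Büchner addition and carbene dimerisation: the C4–H bonds are doubly benzylic and ortho or para to oxygen on both rings (strongly hydridic), the donor/acceptor carbene is selective for such bonds, the bulky ligands disfavour arene approach, and slow addition keeps the diazo concentration low. No ether C–H lies five or six atoms from the carbene because the ring B oxygen carries silicon instead of a benzyl group.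

Step 21
Reactants: 31 (3R,4S)-7-(benzyloxy)-4-{4-(benzyloxy)-2-[(3R)-7-(benzyloxy)chroman-3-yl]-6-methoxyphenyl}-3-{2-[(tert-butyldimethylsilyl)oxy]-4,5-dimethoxyphenyl}chroman-2-one
Product: 32 5-(benzyloxy)-2-[(1S,2R)-1-{4-(benzyloxy)-2-[(3R)-7-(benzyloxy)chroman-3-yl]-6-methoxyphenyl}-2-{2-[(tert-butyldimethylsilyl)oxy]-4,5-dimethoxyphenyl}-3-hydroxypropyl]phenol
Conditions: LiBH4, THF, 0 °C to rt
Reagents that add atoms: none
Why: Hydride reduction of the reactive aryl lactone to the phenol and the primary alcohol; the intermediate aldehyde is reduced faster than it enolises, so C3 should be kept, and the silyl and benzyl ethers are inert.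

Step 22
Reactants: 32 5-(benzyloxy)-2-[(1S,2R)-1-{4-(benzyloxy)-2-[(3R)-7-(benzyloxy)chroman-3-yl]-6-methoxyphenyl}-2-{2-[(tert-butyldimethylsilyl)oxy]-4,5-dimethoxyphenyl}-3-hydroxypropyl]phenol
Product: 33 tert-butyl(2-{(3R,4S)-7-(benzyloxy)-4-[4-(benzyloxy)-2-((3R)-7-(benzyloxy)chroman-3-yl)-6-methoxyphenyl]chroman-3-yl}-4,5-dimethoxyphenoxy)dimethylsilane
Conditions: PPh3, DIAD, THF, 0 °C to rt
Reagents that add atoms: none
Why: Mitsunobu etherification; the ring A phenoxide displaces the activated primary oxygen on C2 (6-exo-tet) and re-forms O1–C2, and the silyl group keeps the ring B oxygen from closing a five-membered ring; neither stereocentre is a reacting centre.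

Step 23
Reactants: 33 tert-butyl(2-{(3R,4S)-7-(benzyloxy)-4-[4-(benzyloxy)-2-((3R)-7-(benzyloxy)chroman-3-yl)-6-methoxyphenyl]chroman-3-yl}-4,5-dimethoxyphenoxy)dimethylsilane
Product: 34 2-{(3R,4S)-7-(benzyloxy)-4-[4-(benzyloxy)-2-((3R)-7-(benzyloxy)chroman-3-yl)-6-methoxyphenyl]chroman-3-yl}-4,5-dimethoxyphenol
Conditions: Bu4NF, AcOH, THF, 0 °C
Reagents that add atoms: none
Why: Fluoride cleavage of the aryl silyl ether, buffered so that the electron-rich phenoxide is not left in a basic medium.

Step 24
Reactants: 34 2-{(3R,4S)-7-(benzyloxy)-4-[4-(benzyloxy)-2-((3R)-7-(benzyloxy)chroman-3-yl)-6-methoxyphenyl]chroman-3-yl}-4,5-dimethoxyphenol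
Product: 35 (3R,4S)-3-(2-hydroxy-4,5-dimethoxyphenyl)-4-{4-hydroxy-2-[(3R)-7-hydroxychroman-3-yl]-6-methoxyphenyl}chroman-7-ol (CNP0266829.1)
Conditions: H2 (1 atm), Pd/C, EtOAc/MeOH, rt
Reagents that add atoms: none
Why: Hydrogenolysis of three benzyl aryl ethers; no C–O bond of either chroman ring is benzylic and C4 has no leaving group, so the skeleton and all three stereocentres should pass unchanged, and the air-sensitive tetraphenol is obtained by filtration.

## Compound list

1 | methyl (3,5-dihydroxyphenyl)acetate | COC(=O)Cc1cc(O)cc(O)c1 | starting material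
2 | methyl (2-formyl-3,5-dihydroxyphenyl)acetate | COC(=O)Cc1cc(O)cc(O)c1C=O | intermediate
3 | methyl [5-(benzyloxy)-2-formyl-3-hydroxyphenyl]acetate | COC(=O)Cc1cc(OCc2ccccc2)cc(O)c1C=O | intermediate
4 | methyl [5-(benzyloxy)-2-formyl-3-methoxyphenyl]acetate | COC(=O)Cc1cc(OCc2ccccc2)cc(OC)c1C=O | intermediate
5 | 3-(benzyloxy)phenol | Oc1cccc(OCc2ccccc2)c1 | starting material
6 | 5-(benzyloxy)-2-iodophenol | Oc1cc(OCc2ccccc2)ccc1I | intermediate
7 | 2-(allyloxy)-4-(benzyloxy)-1-iodobenzene | C=CCOc1cc(OCc2ccccc2)ccc1I | intermediate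
8 | [2-(allyloxy)-4-(benzyloxy)phenyl]magnesium chloride (LiCl complex) | C=CCOc1cc(OCc2ccccc2)ccc1[Mg]Cl | intermediate (not isolated)
9 | chloromagnesium alkoxide of methyl (2-{[2-(allyloxy)-4-(benzyloxy)phenyl](hydroxy)methyl}-5-(benzyloxy)-3-methoxyphenyl)acetate (racemic) | COC(=O)Cc1cc(OCc2ccccc2)cc(OC)c1C(O[Mg]Cl)c1ccc(OCc2ccccc2)cc1OCC=C | intermediate (not isolated)
10 | 1-[2-(allyloxy)-4-(benzyloxy)phenyl]-6-(benzyloxy)-8-methoxyisochroman-3-one (racemic) | O=C1Cc2cc(OCc3ccccc3)cc(OC)c2C(O1)c1ccc(OCc2ccccc2)cc1OCC=C | intermediate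
11 | {2-[2-(allyloxy)-4-(benzyloxy)benzyl]-5-(benzyloxy)-3-methoxyphenyl}acetic acid | OC(=O)Cc1cc(OCc2ccccc2)cc(OC)c1Cc1ccc(OCc2ccccc2)cc1OCC=C | intermediate
12 | (R)-4-benzyloxazolidin-2-one | O=C1N[C@H](Cc2ccccc2)CO1 | starting material
13 | mixed anhydride of 11 with pivalic acid | CC(C)(C)C(=O)OC(=O)Cc1cc(OCc2ccccc2)cc(OC)c1Cc1ccc(OCc2ccccc2)cc1OCC=C | intermediate (not isolated)
14 | (R)-4-benzyl-3-({2-[2-(allyloxy)-4-(benzyloxy)benzyl]-5-(benzyloxy)-3-methoxyphenyl}acetyl)oxazolidin-2-one | O=C1OC[C@@H](Cc2ccccc2)N1C(=O)Cc1cc(OCc2ccccc2)cc(OC)c1Cc1ccc(OCc2ccccc2)cc1OCC=C | intermediate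
15 | 4-(benzyloxy)-2-hydroxybenzaldehyde | O=Cc1ccc(OCc2ccccc2)cc1O | starting material
16 | 2-(allyloxy)-4-(benzyloxy)benzaldehyde | O=Cc1ccc(OCc2ccccc2)cc1OCC=C | intermediate
17 | [2-(allyloxy)-4-(benzyloxy)phenyl]methanol | OCc1ccc(OCc2ccccc2)cc1OCC=C | intermediate
18 | 2-(allyloxy)-4-(benzyloxy)-1-(bromomethyl)benzene | BrCc1ccc(OCc2ccccc2)cc1OCC=C | intermediate
19 | sodium (Z)-enolate of 14 | [Na+].[O-]/C(=C\c1cc(OCc2ccccc2)cc(OC)c1Cc1ccc(OCc2ccccc2)cc1OCC=C)N1C(=O)OC[C@H]1Cc1ccccc1 | intermediate (not isolated)
20 | (R)-3-[(2R)-3-[2-(allyloxy)-4-(benzyloxy)phenyl]-2-{2-[2-(allyloxy)-4-(benzyloxy)benzyl]-5-(benzyloxy)-3-methoxyphenyl}propanoyl]-4-benzyloxazolidin-2-one | O=C1OC[C@@H](Cc2ccccc2)N1C(=O)[C@H](Cc1ccc(OCc2ccccc2)cc1OCC=C)c1cc(OCc2ccccc2)cc(OC)c1Cc1ccc(OCc2ccccc2)cc1OCC=C | intermediate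
21 | (2R)-3-[2-(allyloxy)-4-(benzyloxy)phenyl]-2-{2-[2-(allyloxy)-4-(benzyloxy)benzyl]-5-(benzyloxy)-3-methoxyphenyl}propan-1-ol | OC[C@H](Cc1ccc(OCc2ccccc2)cc1OCC=C)c1cc(OCc2ccccc2)cc(OC)c1Cc1ccc(OCc2ccccc2)cc1OCC=C | intermediate
22 | (2R)-2-{5-(benzyloxy)-2-[4-(benzyloxy)-2-hydroxybenzyl]-3-methoxyphenyl}-3-[4-(benzyloxy)-2-hydroxyphenyl]propan-1-ol | OC[C@H](Cc1ccc(OCc2ccccc2)cc1O)c1cc(OCc2ccccc2)cc(OC)c1Cc1ccc(OCc2ccccc2)cc1O | intermediate
23 | 5-(benzyloxy)-2-({4-(benzyloxy)-2-[(3R)-7-(benzyloxy)chroman-3-yl]-6-methoxyphenyl}methyl)phenol | Oc1cc(OCc2ccccc2)ccc1Cc1c(OC)cc(OCc2ccccc2)cc1[C@@H]1COc2cc(OCc3ccccc3)ccc2C1 | intermediate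
24 | (2-bromo-4,5-dimethoxyphenyl)acetic acid | COc1cc(Br)c(CC(=O)O)cc1OC | starting material
25 | (2-hydroxy-4,5-dimethoxyphenyl)acetic acid | COc1cc(O)c(CC(=O)O)cc1OC | intermediate
26 | tert-butyldimethylsilyl {2-[(tert-butyldimethylsilyl)oxy]-4,5-dimethoxyphenyl}acetate | COc1cc(O[Si](C)(C)C(C)(C)C)c(CC(=O)O[Si](C)(C)C(C)(C)C)cc1OC | intermediate (not isolated)
27 | {2-[(tert-butyldimethylsilyl)oxy]-4,5-dimethoxyphenyl}acetic acid | COc1cc(O[Si](C)(C)C(C)(C)C)c(CC(=O)O)cc1OC | intermediate
28 | 5-(benzyloxy)-2-({4-(benzyloxy)-2-[(3R)-7-(benzyloxy)chroman-3-yl]-6-methoxyphenyl}methyl)phenyl {2-[(tert-butyldimethylsilyl)oxy]-4,5-dimethoxyphenyl}acetate | COc1cc(O[Si](C)(C)C(C)(C)C)c(cc1OC)CC(=O)Oc1cc(OCc2ccccc2)ccc1Cc1c(OC)cc(OCc2ccccc2)cc1[C@@H]1COc2cc(OCc3ccccc3)ccc2C1 | intermediate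
29 | 5-(benzyloxy)-2-({4-(benzyloxy)-2-[(3R)-7-(benzyloxy)chroman-3-yl]-6-methoxyphenyl}methyl)phenyl diazo{2-[(tert-butyldimethylsilyl)oxy]-4,5-dimethoxyphenyl}acetate | COc1cc(O[Si](C)(C)C(C)(C)C)c(cc1OC)C(=[N+]=[N-])C(=O)Oc1cc(OCc2ccccc2)ccc1Cc1c(OC)cc(OCc2ccccc2)cc1[C@@H]1COc2cc(OCc3ccccc3)ccc2C1 | intermediate (precursor of the key step)
30 | (3S,4S)-7-(benzyloxy)-4-{4-(benzyloxy)-2-[(3R)-7-(benzyloxy)chroman-3-yl]-6-methoxyphenyl}-3-{2-[(tert-butyldimethylsilyl)oxy]-4,5-dimethoxyphenyl}chroman-2-one (cis) | COc1cc(O[Si](C)(C)C(C)(C)C)c(cc1OC)[C@H]1C(=O)Oc2cc(OCc3ccccc3)ccc2[C@H]1c1c(OC)cc(OCc2ccccc2)cc1[C@@H]1COc2cc(OCc3ccccc3)ccc2C1 | intermediate (not isolated)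
31 | (3R,4S)-7-(benzyloxy)-4-{4-(benzyloxy)-2-[(3R)-7-(benzyloxy)chroman-3-yl]-6-methoxyphenyl}-3-{2-[(tert-butyldimethylsilyl)oxy]-4,5-dimethoxyphenyl}chroman-2-one (trans) | COc1cc(O[Si](C)(C)C(C)(C)C)c(cc1OC)[C@@H]1C(=O)Oc2cc(OCc3ccccc3)ccc2[C@H]1c1c(OC)cc(OCc2ccccc2)cc1[C@@H]1COc2cc(OCc3ccccc3)ccc2C1 | intermediate (product of the key step)
32 | 5-(benzyloxy)-2-[(1S,2R)-1-{4-(benzyloxy)-2-[(3R)-7-(benzyloxy)chroman-3-yl]-6-methoxyphenyl}-2-{2-[(tert-butyldimethylsilyl)oxy]-4,5-dimethoxyphenyl}-3-hydroxypropyl]phenol | COc1cc(O[Si](C)(C)C(C)(C)C)c(cc1OC)[C@H](CO)[C@@H](c1ccc(OCc2ccccc2)cc1O)c1c(OC)cc(OCc2ccccc2)cc1[C@@H]1COc2cc(OCc3ccccc3)ccc2C1 | intermediate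
33 | tert-butyl(2-{(3R,4S)-7-(benzyloxy)-4-[4-(benzyloxy)-2-((3R)-7-(benzyloxy)chroman-3-yl)-6-methoxyphenyl]chroman-3-yl}-4,5-dimethoxyphenoxy)dimethylsilane | COc1cc(O[Si](C)(C)C(C)(C)C)c(cc1OC)[C@@H]1COc2cc(OCc3ccccc3)ccc2[C@H]1c1c(OC)cc(OCc2ccccc2)cc1[C@@H]1COc2cc(OCc3ccccc3)ccc2C1 | intermediate
34 | 2-{(3R,4S)-7-(benzyloxy)-4-[4-(benzyloxy)-2-((3R)-7-(benzyloxy)chroman-3-yl)-6-methoxyphenyl]chroman-3-yl}-4,5-dimethoxyphenol | COc1cc(O)c(cc1OC)[C@@H]1COc2cc(OCc3ccccc3)ccc2[C@H]1c1c(OC)cc(OCc2ccccc2)cc1[C@@H]1COc2cc(OCc3ccccc3)ccc2C1 | intermediate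
35 | (3R,4S)-3-(2-hydroxy-4,5-dimethoxyphenyl)-4-{4-hydroxy-2-[(3R)-7-hydroxychroman-3-yl]-6-methoxyphenyl}chroman-7-ol | COc1cc(O)c([C@@H]2COc3cc(O)ccc3[C@H]2c2c(OC)cc(O)cc2[C@@H]2COc3cc(O)ccc3C2)cc1OC | target

## Step count and least certain steps

Total step count: 24.

Longest linear sequence: 17 steps, from 1 to 35 through steps 1, 2, 3, 6, 7, 8, 12, 13, 14, 15, 18, 19, 20, 21, 22, 23 and 24.

**Step 20 (key step).** The most likely failure is attack of the carbene on the π system of ring A at C8, the carbon between the ester oxygen and the benzyloxy group, or carbene dimerisation. The cause is that the aryl ester must first rotate into its less populated s-cis form before the C4–H bonds come within reach. A second concern is weak discrimination between the two C4 hydrogens if catalyst and C3′ are mismatched. The fallback uses known chemistry and sets out from 23. Oxidation with Ag2O in CH2Cl2 should give the ortho-quinone methide F1. Acid 27 is converted with t-BuCOCl and i-Pr2NEt into the mixed pivalic anhydride F2, from which HyperBTM generates the ammonium enolate. Michael addition to C4 of F1, lactonisation by the phenoxide and DBU equilibration should give 31, where the route is rejoined.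

**Step 6.** The most likely failure is enolisation of the arylacetate by the Grignard reagent, or incomplete lactonisation, because the aldehyde is di-ortho-substituted and deactivated by two donor oxygens. Formation of some 4-iodo isomer in step 4 would add to the problem. The fallback is a boron-templated ortho-hydroxyalkylation that sets out from 4 and 5 and also bypasses steps 4 and 5. PhB(OH)2 and catalytic propionic acid in refluxing toluene with removal of water should give the 4H-1,3,2-benzodioxaborin F3, in which the C–C bond forms only ortho to the phenol oxygen. Et3SiH/CF3CO2H reduces it to the ortho-benzylphenol methyl ester F4. Allyl bromide and K2CO3 give the allyl ether F5, and LiOH in THF/H2O returns to 11.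

**Step 19.** The most likely failure is fragmentation of the aryl ester enolate by loss of the phenoxide of 23 (ketene formation), or removal of the aryl silyl ether by DBU. The fallback builds the diazo ester by arylation in place of diazo transfer and sets out from 23. Bromoacetyl bromide and pyridine give the bromoacetate F6, and N,N′-ditosylhydrazine with DBU converts it into the diazoacetate F7. Commercial 3,4-dimethoxyphenol is iodinated with N-iodosuccinimide to 2-iodo-4,5-dimethoxyphenol F8 and silylated to the aryl iodide F9. Palladium-catalysed coupling of F7 with F9 (Pd(PPh3)4, Ag2CO3, Et3N, toluene, rt), which keeps the diazo group, returns to 29.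

**Step 22.** The most likely failure is participation of the electron-rich ring B (para-methoxy, ortho-silyloxy) in the departure of the oxyphosphonium group, a phenonium pathway that leads to ring contraction. Migration of the silyl group to the primary alkoxide during step 21 would have a similar effect. The fallback sets out from 31 and never forms the primary alcohol. i-Bu2AlH at –78 °C gives the lactol F10, and Et3SiH/BF3·OEt2 reduces it through the oxocarbenium ion to 33.

## Further compounds

F1 | step 20 | ortho-quinone methide from 23: 3-(benzyloxy)-6-({4-(benzyloxy)-2-[(3R)-7-(benzyloxy)chroman-3-yl]-6-methoxyphenyl}methylidene)cyclohexa-2,4-dien-1-one | O=C1C=C(OCc2ccccc2)C=CC1=Cc1c(OC)cc(OCc2ccccc2)cc1[C@@H]1COc2cc(OCc3ccccc3)ccc2C1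
F2 | step 20 | mixed anhydride of 27 with pivalic acid | COc1cc(O[Si](C)(C)C(C)(C)C)c(CC(=O)OC(=O)C(C)(C)C)cc1OC
F3 | step 6 | methyl {5-(benzyloxy)-2-[7-(benzyloxy)-2-phenyl-4H-1,3,2-benzodioxaborin-4-yl]-3-methoxyphenyl}acetate (racemic) | COC(=O)Cc1cc(OCc2ccccc2)cc(OC)c1C1OB(c2ccccc2)Oc2cc(OCc3ccccc3)ccc12
F4 | step 6 | methyl {5-(benzyloxy)-2-[4-(benzyloxy)-2-hydroxybenzyl]-3-methoxyphenyl}acetate | COC(=O)Cc1cc(OCc2ccccc2)cc(OC)c1Cc1ccc(OCc2ccccc2)cc1O
F5 | step 6 | methyl {2-[2-(allyloxy)-4-(benzyloxy)benzyl]-5-(benzyloxy)-3-methoxyphenyl}acetate | COC(=O)Cc1cc(OCc2ccccc2)cc(OC)c1Cc1ccc(OCc2ccccc2)cc1OCC=C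
F6 | step 19 | 5-(benzyloxy)-2-({4-(benzyloxy)-2-[(3R)-7-(benzyloxy)chroman-3-yl]-6-methoxyphenyl}methyl)phenyl bromoacetate | BrCC(=O)Oc1cc(OCc2ccccc2)ccc1Cc1c(OC)cc(OCc2ccccc2)cc1[C@@H]1COc2cc(OCc3ccccc3)ccc2C1
F7 | step 19 | 5-(benzyloxy)-2-({4-(benzyloxy)-2-[(3R)-7-(benzyloxy)chroman-3-yl]-6-methoxyphenyl}methyl)phenyl diazoacetate | [N-]=[N+]=CC(=O)Oc1cc(OCc2ccccc2)ccc1Cc1c(OC)cc(OCc2ccccc2)cc1[C@@H]1COc2cc(OCc3ccccc3)ccc2C1
F8 | step 19 | 2-iodo-4,5-dimethoxyphenol | COc1cc(O)c(I)cc1OC
F9 | step 19 | tert-butyl(2-iodo-4,5-dimethoxyphenoxy)dimethylsilane | COc1cc(O[Si](C)(C)C(C)(C)C)c(I)cc1OC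
F10 | step 22 | (3R,4S)-7-(benzyloxy)-4-{4-(benzyloxy)-2-[(3R)-7-(benzyloxy)chroman-3-yl]-6-methoxyphenyl}-3-{2-[(tert-butyldimethylsilyl)oxy]-4,5-dimethoxyphenyl}chroman-2-ol (anomeric mixture) | COc1cc(O[Si](C)(C)C(C)(C)C)c(cc1OC)[C@@H]1C(O)Oc2cc(OCc3ccccc3)ccc2[C@H]1c1c(OC)cc(OCc2ccccc2)cc1[C@@H]1COc2cc(OCc3ccccc3)ccc2C1
A1 | alternative 1 | secondary pinacol boronic ester with ring B and boron on C3, ring A and ring D on C4 | COc1cc(OCc2ccccc2)c(cc1OC)[C@H](B1OC(C)(C)C(C)(C)O1)[C@@H](c1ccc(OCc2ccccc2)cc1OCOC)c1c(OC)cc(OCc2ccccc2)cc1[C@@H]1COc2cc(OCc3ccccc3)ccc2C1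
A2 | alternative 1 | (E)-2-(2-{4-(benzyloxy)-2-[(3R)-7-(benzyloxy)chroman-3-yl]-6-methoxyphenyl}ethenyl)-4,4,5,5-tetramethyl-1,3,2-dioxaborolane | B1(OC(C)(C)C(C)(C)O1)/C=C/c1c(OC)cc(OCc2ccccc2)cc1[C@@H]1COc2cc(OCc3ccccc3)ccc2C1
A3 | alternative 1 | 4-(benzyloxy)-2-(methoxymethoxy)phenyl trifluoromethanesulfonate | COCOc1cc(OCc2ccccc2)ccc1OS(=O)(=O)C(F)(F)F
A4 | alternative 1 | 1-(benzyloxy)-2-bromo-4,5-dimethoxybenzene | COc1cc(Br)c(OCc2ccccc2)cc1OC
A5 | alternative 2 | [4-(benzyloxy)-2-(methoxymethoxy)phenyl]{2-[(3R)-7-(benzyloxy)chroman-3-yl]-4-hydroxy-6-methoxyphenyl}methanone | O=C(c1ccc(OCc2ccccc2)cc1OCOC)c1c(OC)cc(O)cc1[C@@H]1COc2cc(OCc3ccccc3)ccc2C1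
A6 | alternative 2 | 1-[4-(benzyloxy)-2-(methoxymethoxy)phenyl]-3-[7-(benzyloxy)chroman-3-yl]prop-2-yn-1-one (single enantiomer, configured as in the target) | O=C(C#C[C@@H]1COc2cc(OCc3ccccc3)ccc2C1)c1ccc(OCc2ccccc2)cc1OCOC
A7 | alternative 2 | 1,1-dimethoxy-3-(trimethylsilyloxy)buta-1,3-diene | COC(OC)=CC(=C)O[Si](C)(C)C
A8 | alternative 3 | tetra-O-benzyl trans-3,4-diaryl-3,4-dihydrocoumarin | COc1cc(OCc2ccccc2)c(cc1OC)[C@@H]1C(=O)Oc2cc(OCc3ccccc3)ccc2[C@H]1c1c(OC)cc(OCc2ccccc2)cc1[C@@H]1COc2cc(OCc3ccccc3)ccc2C1
A9 | alternative 3 | 5-(benzyloxy)-2-[{4-(benzyloxy)-2-[(3R)-7-(benzyloxy)chroman-3-yl]-6-methoxyphenyl}(4-methylbenzenesulfonyl)methyl]phenol | Cc1ccc(cc1)S(=O)(=O)C(c1ccc(OCc2ccccc2)cc1O)c1c(OC)cc(OCc2ccccc2)cc1[C@@H]1COc2cc(OCc3ccccc3)ccc2C1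
A10 | alternative 3 | ortho-quinone methide released from A9 | O=C1C=C(OCc2ccccc2)C=CC1=Cc1c(OC)cc(OCc2ccccc2)cc1[C@@H]1COc2cc(OCc3ccccc3)ccc2C1
A11 | alternative 3 | [2-(benzyloxy)-4,5-dimethoxyphenyl]acetic acid | COc1cc(OCc2ccccc2)c(CC(=O)O)cc1OC
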